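The target is cut between C2 of the γ-pyrone (ring C) and C1′ of the catechol ring B. One oxidative boron-Heck reaction joins commercial 5,7-dihydroxychromone to [3,4-bis(benzyloxy)phenyl]boronic acid. It exploits the polarised vinylogous ester O1–C2(H)=C3–C4=O of ring C: the aryl–palladium adds at C2 and β-hydride loss restores the pyrone, so a C–H bond is arylated without halide or prior activation. The A ring is then completed on the flavone: Elbs persulfate oxidation installs O-8 para to the 5-OH, the most acidic hydroxyl (7-OH) is sulfated, and hydrogenolysis frees the catechol.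

Key step: step 1

Remark: the target has no stereocentre, so no stereocontrol is needed; aryl hydrogen sulfates 6 and 7 are drawn as free acids like the target but would be handled as ammonium or alkali salts, the acid being liberated by cold cation exchange.

Step 1
Reactants: 1 5,7-dihydroxy-4H-chromen-4-one; 2 [3,4-bis(benzyloxy)phenyl]boronic acid
Product: 3 2-[3,4-bis(benzyloxy)phenyl]-5,7-dihydroxy-4H-chromen-4-one
Conditions: 2 (2 equiv), Pd(OAc)2 (10 mol %), 1,10-phenanthroline (20 mol %), O2 (1 atm), DMF, 80 °C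
Reagents that add atoms: none
Why: Transmetalation of 2 to Pd(II) gives an aryl–Pd species that adds across C2=C3 of the γ-pyrone with the aryl group on the β-carbon C2 and Pd on C3 (a Pd enolate); after C-/O-enolate equilibration, syn β-hydride elimination of H-2 restores the pyrone and O2 reoxidises Pd(0). The closest known reaction type is the oxidative (boron) Heck arylation of chromones and coumarins with arylboronic acids. No ring is closed and no stereocentre is formed. The step needs C2 over C3 selectivity, which the polarity of the vinylogous ester O1–C2=C3–C4=O secures because the aryl group migrates to the electrophilic β-carbon, while C3 would react only by electrophilic palladation, which the pre-formed aryl–Pd bypasses. The chelated 5-OH and the 7-OH are expected to be tolerated, benzyl ethers are inert, and the excess of 2 compensates protodeboronation and homocoupling.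

Step 2
Reactants: 3 2-[3,4-bis(benzyloxy)phenyl]-5,7-dihydroxy-4H-chromen-4-one
Product: 5 2-[3,4-bis(benzyloxy)phenyl]-5,7,8-trihydroxy-4H-chromen-4-one, via flavone 8-O-sulfate potassium salt 4 (not isolated)
Conditions: K2S2O8 (1.2 equiv), aq KOH, pyridine, 0 °C → rt, Ar; then 2 M HCl, 70 °C
Reagents that add atoms: potassium peroxodisulfate, [K+].[K+].[O-]S(=O)(=O)OOS(=O)(=O)[O-]
Why: Elbs persulfate oxidation, in which the A-ring phenolate attacks a peroxide oxygen through C8, the only free position para to O-5 (and ortho to O-7), to give aryl sulfate 4, whose mild acid hydrolysis unmasks the 8-OH only after the air-sensitive alkaline stage is over, while benzyl ethers and the 2-arylpyrone tolerate cold alkali and dilute acid.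

Step 3
Reactants: 5 2-[3,4-bis(benzyloxy)phenyl]-5,7,8-trihydroxy-4H-chromen-4-one
Product: 6 2-[3,4-bis(benzyloxy)phenyl]-5,8-dihydroxy-4-oxo-4H-chromen-7-yl hydrogen sulfate
Conditions: SO3·NMe3 (1.1 equiv), Et3N (1.0 equiv), DMF, 0 °C → rt, Ar
Reagents that add atoms: sulfur trioxide–trimethylamine complex, C[N+](C)(C)S(=O)(=O)[O-]
Why: Phenoxide sulfation with an SO3–amine complex, in which one equivalent of Et3N should ionise only the 7-OH (a vinylogous carboxylic acid para to C4=O) while the 8-OH (meta to the carbonyl, flanked by O1 and O7) and the chelated 5-OH stay protonated, so the sulfuryl group is expected on O-7.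

Step 4
Reactants: 6 2-[3,4-bis(benzyloxy)phenyl]-5,8-dihydroxy-4-oxo-4H-chromen-7-yl hydrogen sulfate
Product: 7 8-hydroxyluteolin 7-sulfate, 2-(3,4-dihydroxyphenyl)-5,8-dihydroxy-4-oxo-4H-chromen-7-yl hydrogen sulfate
Conditions: H2 (1 atm), 10% Pd/C, MeOH–THF, rt, on the triethylammonium salt; then Dowex 50W (H+ form), H2O, 0 °C, lyophilise under Ar
Reagents that add atoms: none
Why: Catalytic hydrogenolysis of the two benzyl ethers, which aryl sulfate monoester salts and the flavone C2=C3 bond are expected to survive at 1 atm, with no acid or Lewis acid that could cleave the sulfate until the brief cold ion exchange.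

Compound list
1 | 5,7-dihydroxy-4H-chromen-4-one (5,7-dihydroxychromone) | O=c1ccoc2cc(O)cc(O)c12 | starting material
2 | [3,4-bis(benzyloxy)phenyl]boronic acid | OB(O)c1ccc(OCc2ccccc2)c(OCc2ccccc2)c1 | starting material
3 | 2-[3,4-bis(benzyloxy)phenyl]-5,7-dihydroxy-4H-chromen-4-one | O=c1cc(-c2ccc(OCc3ccccc3)c(OCc3ccccc3)c2)oc2cc(O)cc(O)c12 | intermediate
4 | potassium 2-[3,4-bis(benzyloxy)phenyl]-5,7-dihydroxy-4-oxo-4H-chromen-8-yl sulfate | O=c1cc(-c2ccc(OCc3ccccc3)c(OCc3ccccc3)c2)oc2c(OS(=O)(=O)[O-])c(O)cc(O)c12.[K+] | intermediate (not isolated)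
5 | 2-[3,4-bis(benzyloxy)phenyl]-5,7,8-trihydroxy-4H-chromen-4-one | O=c1cc(-c2ccc(OCc3ccccc3)c(OCc3ccccc3)c2)oc2c(O)c(O)cc(O)c12 | intermediate
6 | 2-[3,4-bis(benzyloxy)phenyl]-5,8-dihydroxy-4-oxo-4H-chromen-7-yl hydrogen sulfate | O=c1cc(-c2ccc(OCc3ccccc3)c(OCc3ccccc3)c2)oc2c(O)c(OS(=O)(=O)O)cc(O)c12 | intermediate
7 | 8-hydroxyluteolin 7-sulfate | O=c1cc(-c2ccc(O)c(O)c2)oc2c(O)c(OS(=O)(=O)O)cc(O)c12 | target

Total step count: 4
Longest linear sequence: 4 steps (1 → 3 → 5 → 6 → 7); boronic acid 2 is used as purchased.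

Steps most likely to fail

Step 3. The sulfuryl group may be transferred to O-8 or to both catechol oxygens (loss of regiocontrol within the 7,8-diol), and the ionised triol may oxidise in air. The fallback sets out from 3 and comes back at 7, and removes any dependence on O-7/O-8 selectivity. O-Allylation of the only non-chelated hydroxyl of 3 (allyl bromide, K2CO3, DMF) should give 7-(allyloxy)-2-[3,4-bis(benzyloxy)phenyl]-5-hydroxy-4H-chromen-4-one F6. Elbs oxidation under the conditions of step 2 should pass through potassium 7-(allyloxy)-2-[3,4-bis(benzyloxy)phenyl]-5-hydroxy-4-oxo-4H-chromen-8-yl sulfate F7 (not isolated) and give 7-(allyloxy)-2-[3,4-bis(benzyloxy)phenyl]-5,8-dihydroxy-4H-chromen-4-one F8. Benzylation of the free 8-OH (BnBr, K2CO3, acetone; the chelated 5-OH is left) should give 7-(allyloxy)-8-(benzyloxy)-2-[3,4-bis(benzyloxy)phenyl]-5-hydroxy-4H-chromen-4-one F9. Deallylation (Pd(PPh3)4, morpholine, THF) should give 8-(benzyloxy)-2-[3,4-bis(benzyloxy)phenyl]-5,7-dihydroxy-4H-chromen-4-one F10, in which O-7 is the only hydroxyl open to sulfation. SO3·NMe3/Et3N in DMF should then give 8-(benzyloxy)-2-[3,4-bis(benzyloxy)phenyl]-5-hydroxy-4-oxo-4H-chromen-7-yl hydrogen sulfate F11, and hydrogenolysis under the conditions of step 4 removes all three benzyl groups to arrive at 7.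

Step 2. Conversion may be incomplete, the electron-rich phenolate may be over-oxidised by radical pathways of persulfate, and material may be lost in separating the water-soluble sulfate from recovered 3. The fallback sets out from 3 and comes back at 5. Duff formylation (hexamethylenetetramine, AcOH, 100 °C; then aq HCl) at C8, the position ortho to O-7 and para to O-5, should give 2-[3,4-bis(benzyloxy)phenyl]-5,7-dihydroxy-4-oxo-4H-chromene-8-carbaldehyde F4; the site of formylation has to be confirmed and any C6 isomer separated. Acid-mediated Dakin oxidation (H2O2, H3BO3, cat. H2SO4, THF, rt) should proceed through 2-[3,4-bis(benzyloxy)phenyl]-5,7-dihydroxy-4-oxo-4H-chromen-8-yl formate F5 (not isolated), which is hydrolysed on aqueous work-up to 5.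

Step 1. Carbopalladation of the electron-rich enone with its ionisable 7-OH may be slow, so that protodeboronation and homocoupling consume 2 first. The fallback sets out from 1 and comes back at 3; it forms the same C2–C1′ bond at the flavanone oxidation level on a more electrophilic acceptor. Selective acylation of the 7-OH (PivCl, Et3N, CH2Cl2, 0 °C) should give 5-hydroxy-4-oxo-4H-chromen-7-yl pivalate F1. Pd(II)-catalysed conjugate addition of 2 (Pd(TFA)2, 2,2′-bipyridine, AcOH–THF–H2O, 60 °C) should give racemic 2-[3,4-bis(benzyloxy)phenyl]-5-hydroxy-4-oxochroman-7-yl pivalate F2. Dehydrogenation (cat. I2, DMSO, 110 °C) should give 2-[3,4-bis(benzyloxy)phenyl]-5-hydroxy-4-oxo-4H-chromen-7-yl pivalate F3, and methanolysis (K2CO3, MeOH, rt) returns 3.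

Further compounds
F1 | step 1 | 5-hydroxy-4-oxo-4H-chromen-7-yl pivalate | O=c1ccoc2cc(OC(=O)C(C)(C)C)cc(O)c12
F2 | step 1 | racemic 2-[3,4-bis(benzyloxy)phenyl]-5-hydroxy-4-oxochroman-7-yl pivalate | O=C1CC(c2ccc(OCc3ccccc3)c(OCc3ccccc3)c2)Oc2cc(OC(=O)C(C)(C)C)cc(O)c12
F3 | step 1 | 2-[3,4-bis(benzyloxy)phenyl]-5-hydroxy-4-oxo-4H-chromen-7-yl pivalate | O=c1cc(-c2ccc(OCc3ccccc3)c(OCc3ccccc3)c2)oc2cc(OC(=O)C(C)(C)C)cc(O)c12
F4 | step 2 | 2-[3,4-bis(benzyloxy)phenyl]-5,7-dihydroxy-4-oxo-4H-chromene-8-carbaldehyde | O=Cc1c(O)cc(O)c2c(=O)cc(-c3ccc(OCc4ccccc4)c(OCc4ccccc4)c3)oc12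
F5 | step 2 | 2-[3,4-bis(benzyloxy)phenyl]-5,7-dihydroxy-4-oxo-4H-chromen-8-yl formate | O=COc1c(O)cc(O)c2c(=O)cc(-c3ccc(OCc4ccccc4)c(OCc4ccccc4)c3)oc12
F6 | step 3 | 7-(allyloxy)-2-[3,4-bis(benzyloxy)phenyl]-5-hydroxy-4H-chromen-4-one | C=CCOc1cc(O)c2c(=O)cc(-c3ccc(OCc4ccccc4)c(OCc4ccccc4)c3)oc2c1
F7 | step 3 | potassium 7-(allyloxy)-2-[3,4-bis(benzyloxy)phenyl]-5-hydroxy-4-oxo-4H-chromen-8-yl sulfate | C=CCOc1cc(O)c2c(=O)cc(-c3ccc(OCc4ccccc4)c(OCc4ccccc4)c3)oc2c1OS(=O)(=O)[O-].[K+]
F8 | step 3 | 7-(allyloxy)-2-[3,4-bis(benzyloxy)phenyl]-5,8-dihydroxy-4H-chromen-4-one | C=CCOc1cc(O)c2c(=O)cc(-c3ccc(OCc4ccccc4)c(OCc4ccccc4)c3)oc2c1O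
F9 | step 3 | 7-(allyloxy)-8-(benzyloxy)-2-[3,4-bis(benzyloxy)phenyl]-5-hydroxy-4H-chromen-4-one | C=CCOc1cc(O)c2c(=O)cc(-c3ccc(OCc4ccccc4)c(OCc4ccccc4)c3)oc2c1OCc1ccccc1
F10 | step 3 | 8-(benzyloxy)-2-[3,4-bis(benzyloxy)phenyl]-5,7-dihydroxy-4H-chromen-4-one | O=c1cc(-c2ccc(OCc3ccccc3)c(OCc3ccccc3)c2)oc2c(OCc3ccccc3)c(O)cc(O)c12
F11 | step 3 | 8-(benzyloxy)-2-[3,4-bis(benzyloxy)phenyl]-5-hydroxy-4-oxo-4H-chromen-7-yl hydrogen sulfate | O=c1cc(-c2ccc(OCc3ccccc3)c(OCc3ccccc3)c2)oc2c(OCc3ccccc3)c(OS(=O)(=O)O)cc(O)c12
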